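Electrophile left over at the end is my worry: for the next run I must choose between charging more nucleophile and simply waiting longer.

| flask | electrophile | nucleophile | time |
|---|---|---|---|
| blue | 0.0010 M | 1.00 mM | 3.0 min |
| green | 0.0010 M | 1.50 mM | 3.0 min |

    nucleophile + acid set free ⇌ protonated nucleophile, settled at all times (K1 = 4.6 × 10⁶ /M)
    electrophile + nucleophile → acid set free + product (k2 = 280 /M/s)
    nucleophile ⇌ dormant form (K3 = 0.91, k3 = 0.47 /s)

- part of the electrophile that has reacted at the end, blue
- part of the electrophile that has reacted at the end, green
- what raising the concentration of nucleophile from its lowest to its highest value here does to the part of the electrophile that has reacted (changes below 5 percentage points count as none) (it rises / it falls / no change)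

Step 2 starts quick: the half-life of electrophile in blue by step 2 alone, at the charged concentrations, is 2.5 s, far shorter than the 3.0 min allowed. Each electrophile reacted sets one acid free. I hold step 1 at balance, and in blue K1 times c(nucleophile) at the start is 4600, far above one, so that acid takes a second nucleophile. In my reckoning the nucleophile, the limiting reagent, therefore goes two per electrophile. In green nucleophile and dormant form relax towards each other by step 3 alone with a half-life of 0.703 s, shorter than 3.0 min, so I count the dormant form as a store that hands nucleophile back, not as a loss.

My number for blue is 50.0%: the acid stall, c(nucleophile) over two c(electrophile), both as charged. For green it is 75.0%, a rise of 25 percentage points where 5 points counts as a change. Past the stall I reckon nothing, so these two are my estimates, and I lean towards charging nucleophile.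

The forecast says 54.4% for blue, 78.4% for green, and it rises. It starts from the same two marks but adds about 4 points in each flask, where I add none: “only the trace of free nucleophile left by the strong protonation equilibrium keeps it creeping”.

The simulation gives 54.2% for blue and 78.2% for green, and it rises, by 24 points, so the forecast stands. For the forecast's blue figure to go wrong, the charge must differ from the recipe: the simulated blue answer has moved by 5 points at a nucleophile charge of 0.899 mM or 1.10 mM, with the other amounts and the time held. The acid stall moves by 5.1 points at that upper charge, so I weigh the nucleophile closely.

A neighbour of green, charged with 9.0 × 10⁻⁴ M of nucleophile, has an acid stall of 45.0%. The simulation gives 49.3% for it.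

The numbers are assumed; the result is computed.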